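**Target:** (S)-2-allyl-4-[(E)-1-(3,4-dimethoxyphenyl)prop-1-en-2-yl]-4,5-dimethoxycyclohexa-2,5-dien-1-one, C22H26O5. Reading the SMILES gives one stereocenter (C4, S; CIP order OMe > C5 > C8 > C3) and an E alkene (aryl trans to the quaternary ring carbon). Ring numbering: C1 = C=O, C2 bears allyl, C4 is the quaternary carbon, C5 bears OMe; side chain C7 = ArCH, C8 = C(Me).

**Assumption:** the sense of induction of the chiral acid in step 4 cannot be predicted with certainty, so the catalyst antipode that gives the S product is used (both antipodes are accessible) and the configuration is confirmed by chiral HPLC and ECD.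

**Retrosynthetic overview**
1. Target ⇒ C4–C8 bond: 2-allyl-4,4,5-trimethoxycyclohexa-2,5-dienone (a quinone monoketal, i.e. a phenoxenium or vinylogous enolonium equivalent, electrophilic at the former phenol para carbon) + (E)-methyl isoeugenol as alkene nucleophile. A chiral counter-anion sets C4 and loss of H8 sets the E alkene.
2. Quinone monoketal ⇒ 2-allyl-4,5-dimethoxyphenol by oxidative dearomatization in methanol.
3. 2-Allyl-4,5-dimethoxyphenol ⇒ allyl 3,4-dimethoxyphenyl ether (aromatic Claisen) ⇒ 3,4-dimethoxyphenol + allyl bromide.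
4. Rings: none is built. The dienone ring is the benzene ring of 3,4-dimethoxyphenol, dearomatized in the third step; the dimethoxyphenyl ring comes intact from methyl isoeugenol.

**Route**

Step 1
Reactants: 1 3,4-dimethoxyphenol; 2 allyl bromide
Product: 3 allyl 3,4-dimethoxyphenyl ether
Conditions: K2CO3, acetone, reflux
Reagents that add atoms: none
Why: Williamson ether synthesis (SN2 O-allylation of the phenoxide); no stereocenter is involved.

Step 2
Reactants: 3 allyl 3,4-dimethoxyphenyl ether
Product: 5 2-allyl-4,5-dimethoxyphenol, via Claisen dienone 4 (not isolated)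
Conditions: N,N-diethylaniline, 200 °C, N2
Reagents that add atoms: none
Why: Aromatic Claisen rearrangement ([3,3]-sigmatropic shift) to the less hindered ortho carbon, para to the 3-methoxy group, followed by tautomerization of dienone 4 to the phenol; no stereocenter is retained.

Step 3
Reactants: 5 2-allyl-4,5-dimethoxyphenol
Product: 6 2-allyl-4,4,5-trimethoxycyclohexa-2,5-dien-1-one
Conditions: PhI(OAc)2, MeOH, 0 °C
Reagents that add atoms: methanol, CO
Why: Oxidative dearomatization of a para-methoxyphenol with a trivalent iodine reagent, methanol adding at the para carbon to give the quinone monoketal; the terminal alkene is inert and no stereocenter is formed.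

Step 4
Reactants: 6 2-allyl-4,4,5-trimethoxycyclohexa-2,5-dien-1-one; 7 (E)-methyl isoeugenol
Product: 10 (S)-2-allyl-4-[(E)-1-(3,4-dimethoxyphenyl)prop-1-en-2-yl]-4,5-dimethoxycyclohexa-2,5-dien-1-one (target), via oxocarbenium ion 8 (not isolated), via benzylic cation 9 (not isolated)
Conditions: chiral imidodiphosphorimidate Brønsted acid (IDPi, 5 mol %), 7 (1.5 equiv), 5 Å molecular sieves, toluene, −60 °C
Reagents that add atoms: none
Why: Proposed new method: the confined chiral acid ionizes the ketal of 6 to a contact ion pair of methoxy-oxocarbenium 8 (the phenoxenium of 5, in which the normally nucleophilic para carbon has become electrophilic) with the chiral anion; the nucleophilic C8 of alkene 7 attacks C4 on the face left open by the anion, which sets the S quaternary center, and the anion then removes H8 from benzylic cation 9 (E1) to give the conjugated E alkene (aryl anti to the bulky quaternary carbon) and return the acid; the closest known reaction types are acid-promoted substitution of quinone monoketals by alkenes (biomimetic neolignan couplings and formal [3+2] couplings) and asymmetric counteranion-directed additions of alkenes to oxocarbenium ions (catalytic asymmetric Prins-type reactions).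

**Compound list**
1 | 3,4-dimethoxyphenol | COc1ccc(O)cc1OC | starting material
2 | allyl bromide (3-bromoprop-1-ene) | C=CCBr | starting material
3 | allyl 3,4-dimethoxyphenyl ether | C=CCOc1ccc(OC)c(OC)c1 | intermediate
4 | 6-allyl-3,4-dimethoxycyclohexa-2,4-dien-1-one (Claisen dienone, racemic, not isolated) | C=CCC1C=C(OC)C(OC)=CC1=O | intermediate
5 | 2-allyl-4,5-dimethoxyphenol | C=CCc1cc(OC)c(OC)cc1O | intermediate
6 | 2-allyl-4,4,5-trimethoxycyclohexa-2,5-dien-1-one | C=CCC1=CC(OC)(OC)C(OC)=CC1=O | intermediate
7 | (E)-methyl isoeugenol, (E)-1,2-dimethoxy-4-(prop-1-en-1-yl)benzene | C/C=C/c1ccc(OC)c(OC)c1 | starting material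
8 | (5-allyl-2-methoxy-4-oxocyclohexa-2,5-dien-1-ylidene)(methyl)oxonium, paired with the chiral anion (not isolated) | C=CCC1=CC(=[O+]C)C(OC)=CC1=O | intermediate
9 | benzylic cation formed by attack of C8 of 7 on C4 of 8, C4 configured as in 10, paired with the chiral anion (not isolated) | C=CCC1=C[C@](OC)(C(C)[CH+]c2ccc(OC)c(OC)c2)C(OC)=CC1=O | intermediate
10 | (S)-2-allyl-4-[(E)-1-(3,4-dimethoxyphenyl)prop-1-en-2-yl]-4,5-dimethoxycyclohexa-2,5-dien-1-one | C=CCC1=C[C@](OC)(/C(C)=C/c2ccc(OC)c(OC)c2)C(OC)=CC1=O | target

**Step count and risks**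

Total step count: 4. Longest linear sequence: 4 steps (1 → 3 → 5 → 6 → 10); compound 7 is used as purchased. The alkene geometry of 7 is not transferred, because it is lost in cation 9.

Most likely to fail, first: step 4. The likely failure modes are these:
- Cation 8 is also electrophilic at C2, the allyl-bearing carbon. C6 is less of a concern because the C5 methoxy group makes it electron-rich.
- Cation 9 can be trapped by the C5=C6 enol ether to give bicyclo[3.2.1]octane products instead of losing H8.
- The strong acid can oligomerize 7 or re-ionize 10, which would erode the ee.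
- Ion pairing alone may not discriminate well between the faces of a flat cation.

The controls are low temperature, a non-polar solvent, sieves to hold the methanol, slow addition of 7 and a cold quench with a trace of Et3N.

The fallback sets out from 6 and comes back at 10, using normal-polarity 1,2-addition followed by resolution:
- Dilute aqueous HClO4 in THF hydrolyses 6 to 2-allyl-5-methoxy-1,4-benzoquinone F1.
- Sonogashira coupling of commercial 4-iodo-1,2-dimethoxybenzene with propyne (PdCl2(PPh3)2, CuI, Et3N) gives 1,2-dimethoxy-4-(prop-1-yn-1-yl)benzene F2.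
- Hydrozirconation with a slight excess of Cp2Zr(H)Cl (thermodynamic control, zirconium on the methyl-bearing carbon) gives the (E)-alkenylzirconocene chloride F3, and iodine converts it to (E)-4-(2-iodoprop-1-en-1-yl)-1,2-dimethoxybenzene F4.
- Iodine–lithium exchange (t-BuLi, Et2O, −78 °C) gives (Z)-[1-(3,4-dimethoxyphenyl)prop-1-en-2-yl]lithium F5 (aryl trans to lithium).
- F5 adds to the more electrophilic carbonyl of F1, the one next to the methoxy-bearing carbon (the other is a vinylogous ester). Work-up with aqueous NH4Cl gives racemic 2-allyl-4-hydroxy-5-methoxy-4-[(E)-1-(3,4-dimethoxyphenyl)prop-1-en-2-yl]cyclohexa-2,5-dien-1-one F6.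
- Preparative chiral-phase SFC gives the (S)-quinol F7, and O-methylation (NaH, MeI, THF, 0 °C) gives 10.

Second: step 2. The Claisen rearrangement can also deliver the allyl group to the carbon between the two oxygens, giving 2-allyl-3,4-dimethoxyphenol, which must be separated from 5. The fallback sets out from 1 and comes back at 5. Bromination of 1 with NBS in MeCN at 0 °C goes ortho to OH and para to the 3-methoxy group and gives 2-bromo-4,5-dimethoxyphenol F8. Stille coupling with allyltributylstannane (Pd(PPh3)4, toluene, 100 °C) then gives 5 as a single regioisomer.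

Third: step 3. The risks are attack of methanol at the allyl-bearing ortho carbon, over-oxidation, and loss of the acid-sensitive ketal on isolation. The fallback sets out from 5 and comes back at 6. Methylation of 5 (MeI, K2CO3, acetone) gives 1-allyl-2,4,5-trimethoxybenzene F9. Anodic oxidation (Pt anode, KOH, MeOH, 0 °C, constant current) gives the quinone bisketal 1-allyl-3,3,4,6,6-pentamethoxycyclohexa-1,4-diene F10. Dilute aqueous acetic acid in acetone then hydrolyses one ketal; the ketal at C6 ionizes preferentially because its cation is stabilized through the C4 methoxy enol ether, so the product is 6.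

**Further compounds**
F1 | step 4 | 2-allyl-5-methoxy-1,4-benzoquinone | C=CCC1=CC(=O)C(OC)=CC1=O
F2 | step 4 | 1,2-dimethoxy-4-(prop-1-yn-1-yl)benzene | CC#Cc1ccc(OC)c(OC)c1
F3 | step 4 | (E)-[1-(3,4-dimethoxyphenyl)prop-1-en-2-yl]zirconocene chloride | Cl[Zr](/C(C)=C/c1ccc(OC)c(OC)c1)(C1C=CC=C1)C1C=CC=C1
F4 | step 4 | (E)-4-(2-iodoprop-1-en-1-yl)-1,2-dimethoxybenzene | I/C(C)=C/c1ccc(OC)c(OC)c1
F5 | step 4 | (Z)-[1-(3,4-dimethoxyphenyl)prop-1-en-2-yl]lithium | [Li]/C(C)=C/c1ccc(OC)c(OC)c1
F6 | step 4 | racemic 2-allyl-4-hydroxy-5-methoxy-4-[(E)-1-(3,4-dimethoxyphenyl)prop-1-en-2-yl]cyclohexa-2,5-dien-1-one | C=CCC1=CC(O)(/C(C)=C/c2ccc(OC)c(OC)c2)C(OC)=CC1=O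
F7 | step 4 | (S)-2-allyl-4-hydroxy-5-methoxy-4-[(E)-1-(3,4-dimethoxyphenyl)prop-1-en-2-yl]cyclohexa-2,5-dien-1-one | C=CCC1=C[C@](O)(/C(C)=C/c2ccc(OC)c(OC)c2)C(OC)=CC1=O
F8 | step 2 | 2-bromo-4,5-dimethoxyphenol | COc1cc(O)c(Br)cc1OC
F9 | step 3 | 1-allyl-2,4,5-trimethoxybenzene | C=CCc1cc(OC)c(OC)cc1OC
F10 | step 3 | 1-allyl-3,3,4,6,6-pentamethoxycyclohexa-1,4-diene | C=CCC1=CC(OC)(OC)C(OC)=CC1(OC)OC
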